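The strategy rests on breaking the C5–C6 bond of the cyclopentanone ring (cyclopenta[c]pyridine numbering), the bond between the two fully substituted carbons C5 (pyridine C4a, OH, CO2Me) and C6 (OMe, CH3). The substituent set at C5 is that of a pyridyl(ester) carbene after capture by a hydroxyl group, so a rhodium carbenoid from a 4-pyridyl diazoacetate is combined with the enantiopure enol-ether allylic alcohol (2S,3E)-4-methoxypent-3-en-2-ol. Ylide formation and a [2,3] shift create the C5–O and C5–C6 bonds and both stereocentres at once, without closing a ring. A Heck closure of the ortho bromide onto the resulting propenyl group, ozonolysis and a late Suzuki coupling at the chloride finish the target.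

Key step: step 4

Assumption: the enantiomer of Rh2(DOSP)4 that directs bonding to the required face of the ylide carbon of this ortho-brominated pyridyl carbenoid is taken to be Rh2(S-DOSP)4; the sense of induction would be checked on a small scale, and Rh2(R-DOSP)4 would replace it with no other change.

Assumption: the exocyclic alkene of 8 is drawn Z, as syn insertion followed by syn elimination predicts; its geometry has no bearing on the route because the alkene is cleaved in the next step.

Step 1
Reactants: 1 5-bromo-2-chloro-4-methylpyridine
Product: 2 methyl 2-(5-bromo-2-chloropyridin-4-yl)acetate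
Conditions: LDA (2.2 equiv), THF, −78 °C; (MeO)2CO, −78 → 0 °C; aq NH4Cl
Reagents that add atoms: dimethyl carbonate, COC(=O)OC
Why: Lateral (picolyl) deprotonation of the 4-methyl group by the non-nucleophilic amide should outrun ring metalation and attack at the halogens, the anion is C-acylated by dimethyl carbonate (Claisen-type carbomethoxylation), and the second equivalent of base holds the more acidic product as its enolate until the quench.

Step 2
Reactants: 2 methyl 2-(5-bromo-2-chloropyridin-4-yl)acetate
Product: 3 methyl 2-(5-bromo-2-chloropyridin-4-yl)-2-diazoacetate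
Conditions: p-ABSA, DBU, MeCN, 0 °C → rt
Reagents that add atoms: 4-acetamidobenzenesulfonyl azide (p-ABSA), CC(=O)Nc1ccc(cc1)S(=O)(=O)N=[N+]=[N-]
Why: Regitz diazo transfer: DBU deprotonates the doubly activated methylene and the enolate takes N2 from the sulfonyl azide, and a 4-pyridyl diazoacetate cannot cyclise onto the ring nitrogen as 2-pyridyl analogues do.

Step 3
Reactants: 4 (E)-4-methoxypent-3-en-2-one
Product: 5 (2S,3E)-4-methoxypent-3-en-2-ol
Conditions: (R)-Me-CBS oxazaborolidine (20 mol%), catecholborane (1.5 equiv), toluene, −78 °C; MeOH, then aq NaOH work-up; Et3N-deactivated silica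
Reagents that add atoms: none
Why: Corey–Bakshi–Shibata reduction: the oxazaborolidine binds the ketone oxygen anti to the alkenyl group (the large substituent) and delivers hydride from catecholborane to one face, the (R)-catalyst being expected to give the (S)-carbinol by analogy with other alkenyl methyl ketones, while the low temperature spares the enol ether and the strictly basic work-up protects the acid-labile product.

Step 4
Reactants: 3 methyl 2-(5-bromo-2-chloropyridin-4-yl)-2-diazoacetate; 5 (2S,3E)-4-methoxypent-3-en-2-ol
Product: 7 methyl (2R,3R,4E)-2-(5-bromo-2-chloropyridin-4-yl)-2-hydroxy-3-methoxy-3-methylhex-4-enoate, via oxonium ylide 6 (not isolated)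
Conditions: Rh2(S-DOSP)4 (1 mol%), 5 (1.5 equiv), 4 Å MS, pentane/PhCF3, 0 °C, slow addition of 3 by syringe pump
Reagents that add atoms: none
Why: Proposed new method: Rh2(S-DOSP)4 expels N2 from 3 to give a divalent rhodium donor/acceptor carbenoid whose electrophilic carbon should be attacked by the hydroxyl oxygen of 5 faster than by its hindered trisubstituted enol ether, and the oxonium ylide 6 then undergoes a suprafacial [2,3] shift through a five-membered envelope in which the ylide carbon bonds to the methoxy-bearing alkene terminus as the carbinol C–O bond breaks; the closest known reaction is the rhodium-catalysed tandem ylide formation/[2,3] rearrangement of aryl- and vinyldiazoacetates with chiral secondary allylic alcohols, which has not been shown with an enol-ether terminus or a pyridyl carbenoid. No ring is closed. C3 (the later C6) is set by 1,3-chirality transfer from the (S)-carbinol: with the carbinol methyl pseudo-equatorial (its hydrogen eclipsing the alkene and so avoiding allylic strain with the cis methyl), the new bond forms on the face from which oxygen departs, which for the (E)-enol ether gives the (3R) centre and the (E)-propenyl group. C2 (the later C5) is set by the face of the ylide carbon that bonds, namely an envelope with the pyridyl group under the allyl flap and the ester outside, which the chiral carboxylate ligands of the catalyst are relied on to enforce, giving (2R). The step needs the [2,3] shift to win over cyclopropanation and over simple 1,2-proton transfer; the trisubstituted alkene disfavours the former, and the methoxy group, which stabilises positive charge at the migration terminus, together with the secondary carbinol and the non-polar medium, disfavours the latter. The chlorine next to nitrogen lowers the basicity of the pyridine so that it does not block the axial sites of the catalyst.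

Step 5
Reactants: 7 methyl (2R,3R,4E)-2-(5-bromo-2-chloropyridin-4-yl)-2-hydroxy-3-methoxy-3-methylhex-4-enoate
Product: 8 methyl (5R,6R,7Z)-3-chloro-7-ethylidene-5-hydroxy-6-methoxy-6-methyl-6,7-dihydro-5H-cyclopenta[c]pyridine-5-carboxylate
Conditions: Pd(OAc)2 (5 mol%), P(o-tol)3 (12 mol%), Et3N, MeCN, 80 °C
Reagents that add atoms: none
Why: Intramolecular Heck reaction: zerovalent palladium should insert into the C–Br bond in preference to the C–Cl bond, 5-exo-trig syn insertion into the propenyl alkene forms the C7–C7a bond, and β-hydride elimination of the ring C7–H gives the conjugated exocyclic ethylidene without touching either quaternary centre.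

Step 6
Reactants: 8 methyl (5R,6R,7Z)-3-chloro-7-ethylidene-5-hydroxy-6-methoxy-6-methyl-6,7-dihydro-5H-cyclopenta[c]pyridine-5-carboxylate
Product: 9 methyl (5R,6S)-3-chloro-5-hydroxy-6-methoxy-6-methyl-7-oxo-6,7-dihydro-5H-cyclopenta[c]pyridine-5-carboxylate
Conditions: O3, CH2Cl2/MeOH, −78 °C; Me2S, −78 °C → rt
Reagents that add atoms: ozone, [O-][O+]=O
Why: Ozonolysis with reductive work-up cleaves the only alkene to the C7 ketone, the electron-poor chloropyridine and the tertiary alcohol being inert to ozone at −78 °C, and the change of the C6 descriptor from R to S reflects only the new CIP priorities.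

Step 7
Reactants: 10 (S)-2-methylbutan-1-ol
Product: 12 (2E,4S)-2,4-dimethylhex-2-enal, via (S)-2-methylbutanal 11 (not isolated)
Conditions: TEMPO (10 mol%), PhI(OAc)2, CH2Cl2, rt; aq NaHCO3 wash; then Ph3P=C(CH3)CHO, CH2Cl2, 40 °C
Reagents that add atoms: 2-(triphenylphosphoranylidene)propanal, CC(C=O)=P(c1ccccc1)(c1ccccc1)c1ccccc1
Why: TEMPO/PhI(OAc)2 oxidation stops at the aldehyde, which is kept in solution and away from base, and the Wittig reaction of the stabilised, weakly basic formyl ylide should give the (E)-enal without racemising the α-stereocentre, the α-branched enal being too unreactive to be homologated a second time.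

Step 8
Reactants: 12 (2E,4S)-2,4-dimethylhex-2-enal
Product: 13 2-[(1E,3E,5S)-3,5-dimethylhepta-1,3-dien-1-yl]-4,4,5,5-tetramethyl-1,3,2-dioxaborolane
Conditions: CrCl2 (8 equiv), Cl2CHBpin (2 equiv), LiI (4 equiv), THF, rt
Reagents that add atoms: 2-(dichloromethyl)-4,4,5,5-tetramethyl-1,3,2-dioxaborolane, ClC(Cl)B1OC(C)(C)C(C)(C)O1
Why: Takai–Utimoto boryl olefination: the geminal dichromium species formed from the dihalomethylboronate (after chloride–iodide exchange) adds 1,2 to the aldehyde and eliminates to the (E)-alkenylboronate, and the non-basic conditions leave the allylic stereocentre and the trisubstituted alkene untouched.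

Step 9
Reactants: 9 methyl (5R,6S)-3-chloro-5-hydroxy-6-methoxy-6-methyl-7-oxo-6,7-dihydro-5H-cyclopenta[c]pyridine-5-carboxylate; 13 2-[(1E,3E,5S)-3,5-dimethylhepta-1,3-dien-1-yl]-4,4,5,5-tetramethyl-1,3,2-dioxaborolane
Product: 14 methyl (5R,6S)-3-[(1E,3E,5S)-3,5-dimethylhepta-1,3-dien-1-yl]-5-hydroxy-6-methoxy-6-methyl-7-oxo-6,7-dihydro-5H-cyclopenta[c]pyridine-5-carboxylate
Conditions: Pd(OAc)2 (5 mol%), SPhos (10 mol%), K3PO4, THF/H2O, 40 °C
Reagents that add atoms: none
Why: Suzuki–Miyaura coupling: the C3–Cl bond, activated by the ring nitrogen and the para acyl group, should undergo oxidative addition under mild conditions and couple with retention of the diene geometry, while the weak base and low temperature guard against retro-aldol opening of the β-hydroxy ketone.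

Compound list
1 | 5-bromo-2-chloro-4-methylpyridine | Cc1cc(Cl)ncc1Br | starting material
2 | methyl 2-(5-bromo-2-chloropyridin-4-yl)acetate | COC(=O)Cc1cc(Cl)ncc1Br | intermediate
3 | methyl 2-(5-bromo-2-chloropyridin-4-yl)-2-diazoacetate | COC(=O)C(=[N+]=[N-])c1cc(Cl)ncc1Br | intermediate
4 | (E)-4-methoxypent-3-en-2-one | CO/C(C)=C/C(C)=O | starting material
5 | (2S,3E)-4-methoxypent-3-en-2-ol | C[C@H](O)/C=C(\C)OC | intermediate
6 | oxonium ylide from the carbenoid of 3 and the hydroxyl of 5 (free or rhodium-bound; not isolated) | COC(=O)[C-](c1cc(Cl)ncc1Br)[OH+][C@@H](C)/C=C(\C)OC | intermediate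
7 | methyl (2R,3R,4E)-2-(5-bromo-2-chloropyridin-4-yl)-2-hydroxy-3-methoxy-3-methylhex-4-enoate | C/C=C/[C@@](C)(OC)[C@@](c1cc(Cl)ncc1Br)(O)C(=O)OC | intermediate
8 | methyl (5R,6R,7Z)-3-chloro-7-ethylidene-5-hydroxy-6-methoxy-6-methyl-6,7-dihydro-5H-cyclopenta[c]pyridine-5-carboxylate | Clc1cc2c(cn1)/C(=C/C)[C@@](C)(OC)[C@@]2(O)C(=O)OC | intermediate
9 | methyl (5R,6S)-3-chloro-5-hydroxy-6-methoxy-6-methyl-7-oxo-6,7-dihydro-5H-cyclopenta[c]pyridine-5-carboxylate | Clc1cc2c(cn1)C(=O)[C@@](C)(OC)[C@@]2(O)C(=O)OC | intermediate
10 | (S)-2-methylbutan-1-ol | CC[C@H](C)CO | starting material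
11 | (S)-2-methylbutanal (not isolated) | CC[C@H](C)C=O | intermediate
12 | (2E,4S)-2,4-dimethylhex-2-enal | CC[C@H](C)/C=C(\C)C=O | intermediate
13 | 2-[(1E,3E,5S)-3,5-dimethylhepta-1,3-dien-1-yl]-4,4,5,5-tetramethyl-1,3,2-dioxaborolane | CC[C@H](C)/C=C(C)/C=C/B1OC(C)(C)C(C)(C)O1 | intermediate
14 | methyl (5R,6S)-3-[(1E,3E,5S)-3,5-dimethylhepta-1,3-dien-1-yl]-5-hydroxy-6-methoxy-6-methyl-7-oxo-6,7-dihydro-5H-cyclopenta[c]pyridine-5-carboxylate | CC[C@H](C)/C=C(C)/C=C/c1cc2c(cn1)C(=O)[C@@](C)(OC)[C@@]2(O)C(=O)OC | target

Total step count: 9 steps.
Longest linear sequence: 6 steps (1 → 2 → 3 → 7 → 8 → 9 → 14; steps 1, 2, 4, 5, 6 and 9).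

Steps most likely to fail

Step 4 (the proposed new method). Three processes could defeat it: the carbenoid may be consumed by the electron-rich enol-ether π bond, the ylide may collapse by proton transfer to the plain O–H insertion product, or the wrong face of the ylide carbon may bond and give the C2 epimer. The fallback separates the two bond-forming events and uses known reactions. It sets out from 3 and 5. Rh2(OAc)4 (1 mol%) in CH2Cl2 at room temperature should give, by ordinary O–H insertion, the allyl ether methyl 2-(5-bromo-2-chloropyridin-4-yl)-2-{[(2S,3E)-4-methoxypent-3-en-2-yl]oxy}acetate F1 as a mixture of epimers at the carbon next to the ester, which is of no consequence because that centre is enolised next. Treatment of F1 with LiN(SiMe3)2 in THF from −78 °C to room temperature should form the ester enolate, which undergoes the anionic [2,3]-Wittig rearrangement of an α-allyloxy ester. The same suprafacial chirality transfer from the carbinol fixes C3 and the (E)-propenyl group, and C2 follows from the enolate envelope; any C2 epimer would be removed by chromatography. The fallback comes back to the route at 7, and any 7 formed directly during the insertion is carried along.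

Step 5. The alkylpalladium intermediate may lose a hydrogen from the methyl group and give a vinyl isomer that ozonolysis cannot turn into the ketone, oxidative addition may compete at the C–Cl bond, or closure may take the 6-endo course. The fallback replaces the Heck closure by an acylation of an aryl Grignard reagent and sets out from 7. Ozonolysis (O3, CH2Cl2, −78 °C; Me2S) should give the aldehyde methyl (2R,3S)-2-(5-bromo-2-chloropyridin-4-yl)-2-hydroxy-3-methoxy-3-methyl-4-oxobutanoate F2. Pinnick oxidation (NaClO2, NaH2PO4, 2-methylbut-2-ene, t-BuOH/H2O) should give the acid (2S,3R)-3-(5-bromo-2-chloropyridin-4-yl)-3-hydroxy-2,4-dimethoxy-2-methyl-4-oxobutanoic acid F3. Esterification with Me3SiCHN2 in toluene/MeOH should give the diester dimethyl (2R,3S)-2-(5-bromo-2-chloropyridin-4-yl)-2-hydroxy-3-methoxy-3-methylbutanedioate F4. With i-PrMgCl·LiCl (2.2 equiv, THF, −40 °C) the first equivalent deprotonates the hydroxyl and the second performs bromine–magnesium exchange. The aryl Grignard reagent can reach only the C3 ester (5-exo closure; attack on the other ester would need a four-membered ring) and should give the ketone. The fallback comes back to the route at 9.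

Step 3. Hydride transfer to the deactivated vinylogous-ester carbonyl may be slow, the enantioselectivity on this untried enone may be low, or the boron-bound product may ionise at its allylic C–O bond. The fallback resolves instead of reducing asymmetrically and sets out from 4. LiAlH4 in Et2O at −20 °C with a basic (Fieser) work-up should give the racemic alcohol (E)-4-methoxypent-3-en-2-ol F5. Candida antarctica lipase B (immobilised) with vinyl acetate in hexane/MTBE at room temperature should acylate the (R)-enantiomer to (2R,3E)-4-methoxypent-3-en-2-yl acetate F6 and leave the (S)-alcohol, which is separated on Et3N-deactivated silica. The fallback comes back to the route at 5.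

Further compounds
F1 | step 4 | methyl 2-(5-bromo-2-chloropyridin-4-yl)-2-{[(2S,3E)-4-methoxypent-3-en-2-yl]oxy}acetate (both epimers at C2) | COC(=O)C(O[C@@H](C)/C=C(\C)OC)c1cc(Cl)ncc1Br
F2 | step 5 | methyl (2R,3S)-2-(5-bromo-2-chloropyridin-4-yl)-2-hydroxy-3-methoxy-3-methyl-4-oxobutanoate | O=C[C@@](C)(OC)[C@@](c1cc(Cl)ncc1Br)(O)C(=O)OC
F3 | step 5 | (2S,3R)-3-(5-bromo-2-chloropyridin-4-yl)-3-hydroxy-2,4-dimethoxy-2-methyl-4-oxobutanoic acid | OC(=O)[C@@](C)(OC)[C@@](c1cc(Cl)ncc1Br)(O)C(=O)OC
F4 | step 5 | dimethyl (2R,3S)-2-(5-bromo-2-chloropyridin-4-yl)-2-hydroxy-3-methoxy-3-methylbutanedioate | COC(=O)[C@@](C)(OC)[C@@](c1cc(Cl)ncc1Br)(O)C(=O)OC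
F5 | step 3 | racemic (E)-4-methoxypent-3-en-2-ol | CC(O)/C=C(\C)OC
F6 | step 3 | (2R,3E)-4-methoxypent-3-en-2-yl acetate | C[C@@H](OC(C)=O)/C=C(\C)OC
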